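**Plan**

- Retrosynthesis: cut the C8 ester; then the C8–C9 bond of the ten-membered ring (allylchromium plus aldehyde); then the C1–C2 epoxide and the C1–C10 bond (alkyne plus alkenyl bromide); then, in one stroke, the O1–C6 and C7=C11 bonds of the butenolide; last the C6–C7 and C2–C3 bonds of the chain.
- Enabling feature: in the lactone ring O1–C12(=O)–C11=C7–C6, C6 is a secondary O-bearing carbon bonded directly to C7, which is at ketone oxidation level. An α-hydroxy ketone (C6–OH, C7=O) can therefore take the carboxylate oxygen of a 2-phosphonopropanoic acid at C6 and then its phosphonate carbon (C11) at C7.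
- Forward order: C3–C6 chain, C4–C5 epoxide, C7/C8 unit, butenolide (first ring), C9/C10/C14 unit, (Z)-C1=C2, C1–C2 epoxide, ten-membered ring by C8–C9 closure, C8 ester.
- Stereochemistry: C4 and C5 from Sharpless epoxidation (D-tartrate); C6 from chelate-controlled Zn(BH4)2 reduction (6R) and SN2 inversion in the key step (6S); C1 and C2 from Lindlar reduction (Z) and Shi epoxidation; C8 from the ring-closing transition state.

Key step: step 13

Numbering: germacrane numbering of the target is used for all compounds (ring carbons C1–C10; C11, C12 (lactone C=O) and C13 on C7; C14 on C10; C15 on C4; O1 is the lactone ring oxygen). TBS = tert-butyldimethylsilyl, PMB = 4-methoxybenzyl.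

Assumption: the ring closure of step 22 is taken to deliver the (8S) alcohol; the first fallback deals with the opposite outcome.

**Route**

Step 1
Reactants: 1 3-methylbut-2-en-1-yl acetate (prenyl acetate)
Product: 2 (2E)-4-hydroxy-3-methylbut-2-en-1-yl acetate
Conditions: SeO2 (0.5 equiv), t-BuOOH (2 equiv), salicylic acid (cat.), CH2Cl2, rt
Reagents that add atoms: tert-butyl hydroperoxide, CC(C)(C)OO
Why: Riley-type allylic oxidation with substoichiometric SeO2 (ene reaction, then [2,3]-sigmatropic shift) hydroxylates the methyl group trans to the CH2OAc chain of the trisubstituted alkene, so the (E)-allylic alcohol should result.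

Step 2
Reactants: 2 (2E)-4-hydroxy-3-methylbut-2-en-1-yl acetate
Product: 3 (2E)-4-bromo-3-methylbut-2-en-1-yl acetate
Conditions: CBr4, PPh3, CH2Cl2, 0 °C
Reagents that add atoms: tetrabromomethane, BrC(Br)(Br)Br
Why: Appel bromination, in which bromide displaces the alkoxyphosphonium ion of the primary allylic alcohol by SN2 at 0 °C, should leave the (E)-alkene and the acetate untouched.

Step 3
Reactants: 3 (2E)-4-bromo-3-methylbut-2-en-1-yl acetate; 4 ethynyl(trimethyl)silane
Product: 6 (2E)-3-methylhex-2-en-5-yn-1-ol, via silylated enyne acetate 5 (not isolated)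
Conditions: CuI (20 mol %), NaI (20 mol %), K2CO3 (1.5 equiv), DMF, rt; then MeOH, rt, same flask
Reagents that add atoms: none
Why: Copper-mediated alkynylation of the primary allylic bromide joins C2 to C3 by direct (α) substitution to give the skipped enyne, and methanol added to the carbonate-containing flask should then cleave the acetate and the C-silyl group (transesterification, protodesilylation) without moving the (E)-alkene.

Step 4
Reactants: 6 (2E)-3-methylhex-2-en-5-yn-1-ol
Product: 7 [(2R,3R)-3-methyl-3-(prop-2-yn-1-yl)oxiran-2-yl]methanol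
Conditions: Ti(OiPr)4 (10 mol %), D-(−)-diethyl tartrate (12 mol %), t-BuOOH (2 equiv), 4 Å molecular sieves, CH2Cl2, −20 °C
Reagents that add atoms: tert-butyl hydroperoxide, CC(C)(C)OO
Why: Sharpless asymmetric epoxidation of a geraniol-type (E)-3,3-disubstituted primary allylic alcohol, a favourable substrate class, should with D-(−)-tartrate give the (2R,3R)-epoxy alcohol (mirror image of the (2S,3S) outcome of L-(+)-tartrate with geraniol), which sets C4 and C5.

Step 5
Reactants: 7 [(2R,3R)-3-methyl-3-(prop-2-yn-1-yl)oxiran-2-yl]methanol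
Product: 8 (2S,3R)-3-methyl-3-(prop-2-yn-1-yl)oxirane-2-carbaldehyde
Conditions: Dess–Martin periodinane, NaHCO3, CH2Cl2, 0 °C
Reagents that add atoms: none
Why: Buffered Dess–Martin oxidation converts the primary epoxy alcohol into the epoxy aldehyde under neutral conditions, so neither the epoxide nor C5 should suffer, and the aldehyde is used without purification.

Step 6
Reactants: 9 2-bromoprop-2-en-1-ol
Product: 10 [(2-bromoprop-2-en-1-yl)oxy](tert-butyl)dimethylsilane
Conditions: TBSCl, imidazole, CH2Cl2, 0 °C to rt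
Reagents that add atoms: tert-butyldimethylsilyl chloride, CC(C)(C)[Si](C)(C)Cl
Why: Standard imidazole-mediated silylation of a primary alcohol.

Step 7
Reactants: 8 (2S,3R)-3-methyl-3-(prop-2-yn-1-yl)oxirane-2-carbaldehyde; 10 [(2-bromoprop-2-en-1-yl)oxy](tert-butyl)dimethylsilane
Product: 11 2-[(TBS-oxy)methyl]-1-[(2R,3R)-3-methyl-3-(prop-2-yn-1-yl)oxiran-2-yl]prop-2-en-1-ol (both C6 epimers)
Conditions: CrCl2 (4 equiv), NiCl2 (1 mol %), DMF, rt
Reagents that add atoms: none
Why: Nozaki–Hiyama–Kishi coupling, in which NiCl2 activates the alkenyl bromide and the resulting alkenylchromium species adds to the aldehyde (C6–C7 bond) under non-basic conditions, should spare the terminal alkyne, the epoxide and the β-silyloxy group; the C6 carbinol forms as an epimer mixture, which does not matter because C6 is reset in steps 8 and 9.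

Step 8
Reactants: 11 epimeric allylic epoxy alcohols
Product: 12 2-[(TBS-oxy)methyl]-1-[(2S,3R)-3-methyl-3-(prop-2-yn-1-yl)oxiran-2-yl]prop-2-en-1-one
Conditions: Dess–Martin periodinane, NaHCO3, CH2Cl2, 0 °C to rt
Reagents that add atoms: none
Why: Dess–Martin oxidation of the secondary allylic epoxy alcohol gives the epoxy enone and erases the unselectively formed C6 centre, so both epimers converge on one compound.

Step 9
Reactants: 12 epoxy enone
Product: 13 (1R)-2-[(TBS-oxy)methyl]-1-[(2R,3R)-3-methyl-3-(prop-2-yn-1-yl)oxiran-2-yl]prop-2-en-1-ol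
Conditions: Zn(BH4)2, Et2O, −30 °C
Reagents that add atoms: none
Why: In this chelation-controlled reduction of an α,β-epoxy ketone, Zn(BH4)2 bridges the carbonyl and epoxide oxygens and delivers hydride (1,2-mode) to the carbonyl face turned away from C4 and its methyl group, which should give the erythro (anti) epoxy alcohol, that is the (6R) carbinol, the C6 epimer that the key step inverts.

Step 10
Reactants: 13 (1R)-allylic epoxy alcohol
Product: 15 (3S)-1-(TBS-oxy)-3-hydroxy-3-[(2R,3R)-3-methyl-3-(prop-2-yn-1-yl)oxiran-2-yl]propan-2-one, via ozonide 14 (not isolated)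
Conditions: O3, CH2Cl2, −78 °C (Sudan Red 7B as end-point indicator); then Me2S, −78 °C to rt
Reagents that add atoms: ozone, [O-][O+]=O
Why: Ozonolysis with reductive work-up cleaves the only C=C bond, the 1,1-disubstituted alkene, to the C7 ketone (a terminal alkyne reacts far more slowly with ozone and the indicator marks the end point) and leaves C6 untouched.

Step 11
Reactants: 16 ethyl 2-(diethoxyphosphoryl)prop-2-enoate; 17 (4-methoxyphenyl)methanol
Product: 18 ethyl 2-(diethoxyphosphoryl)-3-(PMB-oxy)propanoate (racemic)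
Conditions: KOtBu (5 mol %), THF, 0 °C
Reagents that add atoms: none
Why: Base-catalysed oxa-Michael addition of the alkoxide to the doubly activated vinylphosphonate needs only catalytic base because the adduct carbanion is protonated by the alcohol.

Step 12
Reactants: 18 ethyl 2-(diethoxyphosphoryl)-3-(PMB-oxy)propanoate
Product: 19 2-(diethoxyphosphoryl)-3-(PMB-oxy)propanoic acid (racemic)
Conditions: Me3SnOH, 1,2-dichloroethane, 70 °C; work-up with 1 M HCl
Reagents that add atoms: trimethyltin hydroxide, C[Sn](C)(C)O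
Why: Ester cleavage by hydroxide transfer from Me3SnOH runs under nearly neutral conditions, which should avoid the retro-oxa-Michael loss of the benzylic alkoxide that aqueous alkali could trigger and leaves the phosphonate ethyl esters intact.

Step 13
Reactants: 15 (3S)-α-hydroxy ketone; 19 2-(diethoxyphosphoryl)-3-(PMB-oxy)propanoic acid
Product: 21 (5S)-4-[(TBS-oxy)methyl]-3-[(PMB-oxy)methyl]-5-[(2R,3R)-3-methyl-3-(prop-2-yn-1-yl)oxiran-2-yl]furan-2(5H)-one, via acyloxy ketone phosphonate 20 (not isolated)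
Conditions: PPh3, diisopropyl azodicarboxylate, toluene, 0 °C to rt; then LiCl, DBU, MeCN, 0 °C, same flask
Reagents that add atoms: none
Why: PPh3 and the azodicarboxylate turn the C6 hydroxyl of 15 into an oxyphosphonium leaving group, the carboxylate of 19 displaces it from the rear (the neighbouring C7 carbonyl speeds this SN2 step) to form the O1–C6 bond in ester 20, and the phosphonate carbon C11 of 20, deprotonated as its lithium chelate by LiCl/DBU, then adds to the C7 ketone and expels diethyl phosphate to form the C7=C11 bond. The closest known reaction types are the Mitsunobu esterification of α-hydroxy ketones and epoxy alcohols with inversion and the intramolecular Horner–Wadsworth–Emmons synthesis of butenolides from α-acyloxy ketones under Masamune–Roush conditions, here run in one flask. The one ring closed is the five-membered lactone O1–C12–C11–C7–C6, by 5-exo-trig attack of C11 on the C7 carbonyl and syn elimination, so the C7=C11 bond lies in the ring and has no geometry to control. The only new stereocenter is C6, controlled by inversion of the (6R) carbinol set in step 9, which turns the erythro epoxy alcohol into the threo (6S) O1–C6 bond of the target. The step needs substitution at C6 rather than enolisation toward C6 (which would open the C4–C5 epoxide) and olefination at C7 rather than any other carbanion pathway: no anionic base is present while the oxyphosphonium ion exists, the phosphonate becomes acidic only after esterification, C7 is the only carbonyl within reach of C11, and LiCl/DBU is too weak to deprotonate C6–H of the product. Loss of 4-methoxybenzyl oxide from the carbanion is a reversible oxa-Michael step and feeds the same olefination.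

Step 14
Reactants: 21 (5S)-butenolide with terminal alkyne; 9 2-bromoprop-2-en-1-ol
Product: 22 (5S)-4-[(TBS-oxy)methyl]-5-{(2R,3R)-3-[4-(hydroxymethyl)pent-4-en-2-yn-1-yl]-3-methyloxiran-2-yl}-3-[(PMB-oxy)methyl]furan-2(5H)-one
Conditions: Pd(PPh3)2Cl2 (5 mol %), CuI (10 mol %), Et3N, THF, 40 °C
Reagents that add atoms: none
Why: Sonogashira coupling of the terminal alkyne with the alkenyl bromide forms the C1–C10 bond and is placed here because C13 still carries an ether that is inert to zerovalent palladium (an allylic acetate at C13 could ionise), while the free allylic alcohol is tolerated.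

Step 15
Reactants: 22 enynol
Product: 23 (5S)-4-[(TBS-oxy)methyl]-5-{(2R,3R)-3-[(2Z)-4-(hydroxymethyl)penta-2,4-dien-1-yl]-3-methyloxiran-2-yl}-3-[(PMB-oxy)methyl]furan-2(5H)-one
Conditions: H2 (1 atm), Pd/CaCO3 poisoned with Pb(OAc)2 (Lindlar catalyst), quinoline, EtOAc, rt, stopped after 1 equiv H2
Reagents that add atoms: none
Why: Lindlar semi-hydrogenation adds H2 syn to the alkyne on the poisoned palladium surface and should stop at the (Z)-alkene, which fixes the cis relationship at C1 and C2, while the tetrasubstituted butenolide alkene and the benzyl-type ether are not reduced.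

Step 16
Reactants: 23 (Z)-dienol
Product: 24 (5S)-4-[(TBS-oxy)methyl]-5-[(2R,3R)-3-{[(2S,3R)-3-(3-hydroxyprop-1-en-2-yl)oxiran-2-yl]methyl}-3-methyloxiran-2-yl]-3-[(PMB-oxy)methyl]furan-2(5H)-one
Conditions: D-glucose-derived spiro N-(4-methylphenyl)oxazolidinone ketone catalyst (C17H19NO6, 25 mol %), KHSO5 (as 2KHSO5·KHSO4·K2SO4), K2CO3, n-Bu4NHSO4, dimethoxyethane/dimethoxymethane–aqueous buffer, −10 to 0 °C
Reagents that add atoms: potassium peroxymonosulfate, [K+].OOS(=O)(=O)[O-]
Why: Shi epoxidation with the ketone made for conjugated cis-alkenes transfers oxygen from the chiral dioxirane in a concerted spiro transition state with the alkenyl group (C10=C14) next to the oxazolidinone, so the cis geometry is kept, the cis-disubstituted C1=C2 bond should be preferred over the 1,1-disubstituted one, and the catalyst should select the (1R,2S) face, the sense it shows with cis-β-methylstyrene.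

Step 17
Reactants: 24 vinyl epoxide alcohol
Product: 25 (5S)-4-[(TBS-oxy)methyl]-5-[(2R,3R)-3-{[(2S,3R)-3-(3-chloroprop-1-en-2-yl)oxiran-2-yl]methyl}-3-methyloxiran-2-yl]-3-[(PMB-oxy)methyl]furan-2(5H)-one
Conditions: N-chlorosuccinimide, Me2S, CH2Cl2, −20 to 0 °C
Reagents that add atoms: N-chlorosuccinimide, ClN1C(=O)CCC1=O
Why: Corey–Kim chlorination, in which the alkoxysulfonium chloride collapses by SN2 attack of chloride at the primary allylic carbon, is neutral and should spare both epoxides; the chloride is chosen over the bromide because it withstands pyridine and HF·pyridine in steps 19 to 21.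

Step 18
Reactants: 25 allylic chloride
Product: 26 (5S)-4-[(TBS-oxy)methyl]-5-[(2R,3R)-3-{[(2S,3R)-3-(3-chloroprop-1-en-2-yl)oxiran-2-yl]methyl}-3-methyloxiran-2-yl]-3-(hydroxymethyl)furan-2(5H)-one
Conditions: DDQ, CH2Cl2/pH 7 phosphate buffer, 0 °C
Reagents that add atoms: none
Why: Oxidative cleavage of the PMB ether by DDQ (benzylic hydride abstraction, then hydrolysis of the oxocarbenium ion) in a buffered two-phase medium should leave the silyl ether, the allylic chloride, the epoxides and the electron-poor alkenes untouched.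

Step 19
Reactants: 26 C13 alcohol
Product: 27 [(5S)-4-[(TBS-oxy)methyl]-5-[(2R,3R)-3-{[(2S,3R)-3-(3-chloroprop-1-en-2-yl)oxiran-2-yl]methyl}-3-methyloxiran-2-yl]-2-oxo-2,5-dihydrofuran-3-yl]methyl acetate
Conditions: Ac2O, pyridine, DMAP (cat.), CH2Cl2, 0 °C
Reagents that add atoms: acetic anhydride, CC(=O)OC(C)=O
Why: DMAP-catalysed acetylation of the only free hydroxyl group installs the C13 acetate of the target.

Step 20
Reactants: 27 C13 acetate
Product: 28 [(5S)-5-[(2R,3R)-3-{[(2S,3R)-3-(3-chloroprop-1-en-2-yl)oxiran-2-yl]methyl}-3-methyloxiran-2-yl]-4-(hydroxymethyl)-2-oxo-2,5-dihydrofuran-3-yl]methyl acetate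
Conditions: HF·pyridine, pyridine, THF, 0 °C
Reagents that add atoms: none
Why: Fluoride-induced desilylation with pyridine-buffered HF·pyridine should free the primary C8 alcohol while the acetate, the allylic chloride and both epoxides survive at 0 °C.

Step 21
Reactants: 28 C8 alcohol
Product: 29 [(5S)-5-[(2R,3R)-3-{[(2S,3R)-3-(3-chloroprop-1-en-2-yl)oxiran-2-yl]methyl}-3-methyloxiran-2-yl]-4-formyl-2-oxo-2,5-dihydrofuran-3-yl]methyl acetate
Conditions: Dess–Martin periodinane, NaHCO3, CH2Cl2, 0 °C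
Reagents that add atoms: none
Why: Buffered Dess–Martin oxidation of the primary allylic alcohol gives the C8 aldehyde under neutral conditions, and the aldehyde is used at once.

Step 22
Reactants: 29 aldehyde allylic chloride
Product: 30 (1R,2S,4R,5R,6S,8S)-13-acetoxy-1,2:4,5-diepoxy-8-hydroxygermacra-7(11),10(14)-dien-12,6-olide
Conditions: CrCl2 (8 equiv), DMF/THF, slow addition of 29 to 2 mM final concentration, rt, no iodide additive
Reagents that add atoms: none
Why: In this intramolecular Nozaki–Hiyama allylation (Barbier type), divalent chromium reduces the allylic chloride in DMF to a 2-substituted allylchromium species with two equivalent CH2 termini, and its addition to the C8 aldehyde through a six-membered chair transition state under high dilution should close the ten-membered ring, create the C10=C14 exocyclic methylene and set C8, taken to be (8S) as stated in the assumption.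

Step 23
Reactants: 31 ethyl 2-(hydroxymethyl)prop-2-enoate
Product: 32 ethyl 2-[(TBS-oxy)methyl]prop-2-enoate
Conditions: TBSCl, imidazole, DMF, rt
Reagents that add atoms: tert-butyldimethylsilyl chloride, CC(C)(C)[Si](C)(C)Cl
Why: Standard imidazole-mediated silylation of a primary alcohol.

Step 24
Reactants: 32 ethyl 2-[(TBS-oxy)methyl]prop-2-enoate
Product: 33 2-[(TBS-oxy)methyl]prop-2-enoic acid
Conditions: LiOH, THF/H2O, 0 °C; then 1 M HCl to pH 3
Reagents that add atoms: lithium hydroxide, [Li+].[OH-]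
Why: Saponification of the ethyl ester with LiOH at 0 °C (acyl–oxygen cleavage) should leave the silyl ether, which is stable to cold aqueous base.

Step 25
Reactants: 30 (8S)-macrocyclic alcohol; 33 2-[(TBS-oxy)methyl]prop-2-enoic acid
Product: 34 (1R,2S,4R,5R,6S,8S)-13-acetoxy-1,2:4,5-diepoxy-8-({2-[(TBS-oxy)methyl]prop-2-enoyl}oxy)germacra-7(11),10(14)-dien-12,6-olide
Conditions: 2,4,6-trichlorobenzoyl chloride, Et3N, THF, rt; then 30, DMAP, toluene, rt
Reagents that add atoms: none
Why: In the Yamaguchi esterification the mixed anhydride of 33 is attacked by DMAP and the acylpyridinium ion acylates the hindered C8 hydroxyl with retention at C8, under conditions too mild to deprotonate C6–H of the butenolide.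

Step 26
Reactants: 34 silyl-protected ester
Product: 35 (1R,2S,4R,5R,6S,8S)-13-acetoxy-1,2:4,5-diepoxy-8-{[2-(hydroxymethyl)prop-2-enoyl]oxy}germacra-7(11),10(14)-dien-12,6-olide (target)
Conditions: HF·pyridine, pyridine, THF, 0 °C
Reagents that add atoms: none
Why: Buffered HF·pyridine removes the primary silyl ether by fluoride attack at silicon and should leave the acetate, the acrylate and both epoxides of the target untouched.

**Compound list**

1 | 3-methylbut-2-en-1-yl acetate | CC(C)=CCOC(C)=O | starting material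
2 | (2E)-4-hydroxy-3-methylbut-2-en-1-yl acetate | CC(=O)OC/C=C(\C)CO | intermediate
3 | (2E)-4-bromo-3-methylbut-2-en-1-yl acetate | CC(=O)OC/C=C(\C)CBr | intermediate
4 | ethynyl(trimethyl)silane | C#C[Si](C)(C)C | starting material
5 | (2E)-3-methyl-6-(trimethylsilyl)hex-2-en-5-yn-1-yl acetate | CC(=O)OC/C=C(\C)CC#C[Si](C)(C)C | intermediate (not isolated)
6 | (2E)-3-methylhex-2-en-5-yn-1-ol | OC/C=C(\C)CC#C | intermediate
7 | [(2R,3R)-3-methyl-3-(prop-2-yn-1-yl)oxiran-2-yl]methanol | C#CC[C@@]1(C)O[C@@H]1CO | intermediate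
8 | (2S,3R)-3-methyl-3-(prop-2-yn-1-yl)oxirane-2-carbaldehyde | C#CC[C@@]1(C)O[C@@H]1C=O | intermediate
9 | 2-bromoprop-2-en-1-ol | OCC(Br)=C | starting material
10 | [(2-bromoprop-2-en-1-yl)oxy](tert-butyl)dimethylsilane | C=C(Br)CO[Si](C)(C)C(C)(C)C | intermediate
11 | (1RS)-2-({[tert-butyl(dimethyl)silyl]oxy}methyl)-1-[(2R,3R)-3-methyl-3-(prop-2-yn-1-yl)oxiran-2-yl]prop-2-en-1-ol, both C6 epimers | C#CC[C@@]1(C)O[C@@H]1C(O)C(=C)CO[Si](C)(C)C(C)(C)C | intermediate
12 | 2-({[tert-butyl(dimethyl)silyl]oxy}methyl)-1-[(2S,3R)-3-methyl-3-(prop-2-yn-1-yl)oxiran-2-yl]prop-2-en-1-one | C#CC[C@@]1(C)O[C@@H]1C(=O)C(=C)CO[Si](C)(C)C(C)(C)C | intermediate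
13 | (1R)-2-({[tert-butyl(dimethyl)silyl]oxy}methyl)-1-[(2R,3R)-3-methyl-3-(prop-2-yn-1-yl)oxiran-2-yl]prop-2-en-1-ol | C#CC[C@@]1(C)O[C@@H]1[C@H](O)C(=C)CO[Si](C)(C)C(C)(C)C | intermediate
14 | 3-({[tert-butyl(dimethyl)silyl]oxy}methyl)-3-{(S)-hydroxy[(2R,3R)-3-methyl-3-(prop-2-yn-1-yl)oxiran-2-yl]methyl}-1,2,4-trioxolane (ozonide of 13, both epimers at the trioxolane carbon) | C#CC[C@@]1(C)O[C@@H]1[C@H](O)C1(CO[Si](C)(C)C(C)(C)C)OOCO1 | intermediate (not isolated)
15 | (3S)-1-{[tert-butyl(dimethyl)silyl]oxy}-3-hydroxy-3-[(2R,3R)-3-methyl-3-(prop-2-yn-1-yl)oxiran-2-yl]propan-2-one | C#CC[C@@]1(C)O[C@@H]1[C@H](O)C(=O)CO[Si](C)(C)C(C)(C)C | intermediate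
16 | ethyl 2-(diethoxyphosphoryl)prop-2-enoate | C=C(C(=O)OCC)P(=O)(OCC)OCC | starting material
17 | (4-methoxyphenyl)methanol | COc1ccc(CO)cc1 | starting material
18 | ethyl 2-(diethoxyphosphoryl)-3-[(4-methoxyphenyl)methoxy]propanoate (racemic) | CCOC(=O)C(COCc1ccc(OC)cc1)P(=O)(OCC)OCC | intermediate
19 | 2-(diethoxyphosphoryl)-3-[(4-methoxyphenyl)methoxy]propanoic acid (racemic) | OC(=O)C(COCc1ccc(OC)cc1)P(=O)(OCC)OCC | intermediate
20 | (1R)-3-{[tert-butyl(dimethyl)silyl]oxy}-1-[(2R,3R)-3-methyl-3-(prop-2-yn-1-yl)oxiran-2-yl]-2-oxopropyl 2-(diethoxyphosphoryl)-3-[(4-methoxyphenyl)methoxy]propanoate (both epimers at the phosphonate carbon) | C#CC[C@@]1(C)O[C@@H]1[C@@H](OC(=O)C(COCc1ccc(OC)cc1)P(=O)(OCC)OCC)C(=O)CO[Si](C)(C)C(C)(C)C | intermediate (not isolated)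
21 | (5S)-4-({[tert-butyl(dimethyl)silyl]oxy}methyl)-3-{[(4-methoxyphenyl)methoxy]methyl}-5-[(2R,3R)-3-methyl-3-(prop-2-yn-1-yl)oxiran-2-yl]furan-2(5H)-one | C#CC[C@@]1(C)O[C@@H]1[C@H]1OC(=O)C(COCc2ccc(OC)cc2)=C1CO[Si](C)(C)C(C)(C)C | intermediate
22 | (5S)-4-({[tert-butyl(dimethyl)silyl]oxy}methyl)-5-{(2R,3R)-3-[4-(hydroxymethyl)pent-4-en-2-yn-1-yl]-3-methyloxiran-2-yl}-3-{[(4-methoxyphenyl)methoxy]methyl}furan-2(5H)-one | OCC(=C)C#CC[C@@]1(C)O[C@@H]1[C@H]1OC(=O)C(COCc2ccc(OC)cc2)=C1CO[Si](C)(C)C(C)(C)C | intermediate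
23 | (5S)-4-({[tert-butyl(dimethyl)silyl]oxy}methyl)-5-{(2R,3R)-3-[(2Z)-4-(hydroxymethyl)penta-2,4-dien-1-yl]-3-methyloxiran-2-yl}-3-{[(4-methoxyphenyl)methoxy]methyl}furan-2(5H)-one | OCC(=C)/C=C\C[C@@]1(C)O[C@@H]1[C@H]1OC(=O)C(COCc2ccc(OC)cc2)=C1CO[Si](C)(C)C(C)(C)C | intermediate
24 | (5S)-4-({[tert-butyl(dimethyl)silyl]oxy}methyl)-5-[(2R,3R)-3-{[(2S,3R)-3-(3-hydroxyprop-1-en-2-yl)oxiran-2-yl]methyl}-3-methyloxiran-2-yl]-3-{[(4-methoxyphenyl)methoxy]methyl}furan-2(5H)-one | OCC(=C)[C@H]1O[C@H]1C[C@@]1(C)O[C@@H]1[C@H]1OC(=O)C(COCc2ccc(OC)cc2)=C1CO[Si](C)(C)C(C)(C)C | intermediate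
25 | (5S)-4-({[tert-butyl(dimethyl)silyl]oxy}methyl)-5-[(2R,3R)-3-{[(2S,3R)-3-(3-chloroprop-1-en-2-yl)oxiran-2-yl]methyl}-3-methyloxiran-2-yl]-3-{[(4-methoxyphenyl)methoxy]methyl}furan-2(5H)-one | ClCC(=C)[C@H]1O[C@H]1C[C@@]1(C)O[C@@H]1[C@H]1OC(=O)C(COCc2ccc(OC)cc2)=C1CO[Si](C)(C)C(C)(C)C | intermediate
26 | (5S)-4-({[tert-butyl(dimethyl)silyl]oxy}methyl)-5-[(2R,3R)-3-{[(2S,3R)-3-(3-chloroprop-1-en-2-yl)oxiran-2-yl]methyl}-3-methyloxiran-2-yl]-3-(hydroxymethyl)furan-2(5H)-one | ClCC(=C)[C@H]1O[C@H]1C[C@@]1(C)O[C@@H]1[C@H]1OC(=O)C(CO)=C1CO[Si](C)(C)C(C)(C)C | intermediate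
27 | [(5S)-4-({[tert-butyl(dimethyl)silyl]oxy}methyl)-5-[(2R,3R)-3-{[(2S,3R)-3-(3-chloroprop-1-en-2-yl)oxiran-2-yl]methyl}-3-methyloxiran-2-yl]-2-oxo-2,5-dihydrofuran-3-yl]methyl acetate | ClCC(=C)[C@H]1O[C@H]1C[C@@]1(C)O[C@@H]1[C@H]1OC(=O)C(COC(C)=O)=C1CO[Si](C)(C)C(C)(C)C | intermediate
28 | [(5S)-5-[(2R,3R)-3-{[(2S,3R)-3-(3-chloroprop-1-en-2-yl)oxiran-2-yl]methyl}-3-methyloxiran-2-yl]-4-(hydroxymethyl)-2-oxo-2,5-dihydrofuran-3-yl]methyl acetate | ClCC(=C)[C@H]1O[C@H]1C[C@@]1(C)O[C@@H]1[C@H]1OC(=O)C(COC(C)=O)=C1CO | intermediate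
29 | [(5S)-5-[(2R,3R)-3-{[(2S,3R)-3-(3-chloroprop-1-en-2-yl)oxiran-2-yl]methyl}-3-methyloxiran-2-yl]-4-formyl-2-oxo-2,5-dihydrofuran-3-yl]methyl acetate | ClCC(=C)[C@H]1O[C@H]1C[C@@]1(C)O[C@@H]1[C@H]1OC(=O)C(COC(C)=O)=C1C=O | intermediate
30 | (1R,2S,4R,5R,6S,8S)-13-acetoxy-1,2:4,5-diepoxy-8-hydroxygermacra-7(11),10(14)-dien-12,6-olide | O[C@H]1CC(=C)[C@H]2O[C@H]2C[C@@]2(C)O[C@@H]2[C@H]2OC(=O)C(COC(C)=O)=C12 | intermediate
31 | ethyl 2-(hydroxymethyl)prop-2-enoate | C=C(CO)C(=O)OCC | starting material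
32 | ethyl 2-({[tert-butyl(dimethyl)silyl]oxy}methyl)prop-2-enoate | C=C(CO[Si](C)(C)C(C)(C)C)C(=O)OCC | intermediate
33 | 2-({[tert-butyl(dimethyl)silyl]oxy}methyl)prop-2-enoic acid | C=C(CO[Si](C)(C)C(C)(C)C)C(O)=O | intermediate
34 | (1R,2S,4R,5R,6S,8S)-13-acetoxy-8-{[2-({[tert-butyl(dimethyl)silyl]oxy}methyl)prop-2-enoyl]oxy}-1,2:4,5-diepoxygermacra-7(11),10(14)-dien-12,6-olide | C=C(CO[Si](C)(C)C(C)(C)C)C(=O)O[C@H]1CC(=C)[C@H]2O[C@H]2C[C@@]2(C)O[C@@H]2[C@H]2OC(=O)C(COC(C)=O)=C12 | intermediate
35 | (1R,2S,4R,5R,6S,8S)-13-acetoxy-1,2:4,5-diepoxy-8-{[2-(hydroxymethyl)prop-2-enoyl]oxy}germacra-7(11),10(14)-dien-12,6-olide | C=C(CO)C(=O)O[C@H]1CC(=C)[C@H]2O[C@H]2C[C@@]2(C)O[C@@H]2[C@H]2OC(=O)C(COC(C)=O)=C12 | target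

**Totals**

Total step count: 26. Longest linear sequence: 21 steps (steps 1–5, 7–10, 13–22, 25, 26).

**Steps most likely to fail, with fallbacks**

Step 22 (ring closure). What may go wrong: poor facial selectivity in the addition of the allylchromium unit to the C8 aldehyde, so that attack on the opposite face dominates. Fallback: the route sets out from 29 as before; the same ring closure then delivers (1R,2S,4R,5R,6S,8R)-13-acetoxy-1,2:4,5-diepoxy-8-hydroxygermacra-7(11),10(14)-dien-12,6-olide F1. This epimer is esterified with acid 33 under Mitsunobu conditions (PPh3, diisopropyl azodicarboxylate, toluene, 0 °C), which forms the C8–O bond with inversion, so that C8 is fixed by an SN2 step and not by the cyclisation. The fallback comes back to the route at 34.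

Step 13 (key step). What may go wrong: collapse of the crowded C6 oxyphosphonium ion by acyl transfer with retention or by elimination instead of rear-side displacement. Fallback: the route sets out from 15, which is sulfonylated (methanesulfonic anhydride, pyridine, CH2Cl2, −20 °C) to (1S)-3-(TBS-oxy)-1-[(2R,3R)-3-methyl-3-(prop-2-yn-1-yl)oxiran-2-yl]-2-oxopropyl methanesulfonate F2. The cesium salt of 19 (Cs2CO3, DMF, rt) then displaces the α-keto sulfonate with inversion to give 20, isolated this time, and LiCl/DBU in MeCN closes 20 by the same olefination. The fallback comes back to the route at 21.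

Step 16 (epoxidation of the diene). What may go wrong: oxygen transfer to the 1,1-disubstituted C10=C14 bond or to the wrong face of C1=C2, that is low regio- or face selectivity of the chiral dioxirane on this diene. Fallback: the C1–C2 epoxide is put in after ring closure, where the ring and not a catalyst decides the face. The route sets out from 23 and runs through these stages:
- Corey–Kim chlorination (N-chlorosuccinimide, Me2S) gives the (2Z)-dienyl allylic chloride F3.
- DDQ removes the PMB group to give the C13 alcohol of the diene series F4.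
- Ac2O/pyridine gives the C13 acetate of the diene series F5.
- Buffered HF·pyridine gives the C8 alcohol of the diene series F6.
- Dess–Martin oxidation gives the C8 aldehyde of the diene series F7.
- CrCl2 in DMF/THF under high dilution closes the ring to (1Z,4R,5R,6S,8S)-13-acetoxy-4,5-epoxy-8-hydroxygermacra-1,7(11),10(14)-trien-12,6-olide F8.
- Dimethyldioxirane (acetone, −20 °C) should then epoxidise the cis C1=C2 bond from the open outer face of the ten-membered ring, before the exocyclic methylene and the electron-poor alkenes react.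

The fallback comes back to the route at 30.

**Further compounds**

F1 | step 22 | (1R,2S,4R,5R,6S,8R)-13-acetoxy-1,2:4,5-diepoxy-8-hydroxygermacra-7(11),10(14)-dien-12,6-olide | O[C@@H]1CC(=C)[C@H]2O[C@H]2C[C@@]2(C)O[C@@H]2[C@H]2OC(=O)C(COC(C)=O)=C12
F2 | step 13 | (1S)-3-{[tert-butyl(dimethyl)silyl]oxy}-1-[(2R,3R)-3-methyl-3-(prop-2-yn-1-yl)oxiran-2-yl]-2-oxopropyl methanesulfonate | C#CC[C@@]1(C)O[C@@H]1[C@H](OS(C)(=O)=O)C(=O)CO[Si](C)(C)C(C)(C)C
F3 | step 16 | (5S)-4-({[tert-butyl(dimethyl)silyl]oxy}methyl)-5-{(2R,3R)-3-[(2Z)-4-(chloromethyl)penta-2,4-dien-1-yl]-3-methyloxiran-2-yl}-3-{[(4-methoxyphenyl)methoxy]methyl}furan-2(5H)-one | ClCC(=C)/C=C\C[C@@]1(C)O[C@@H]1[C@H]1OC(=O)C(COCc2ccc(OC)cc2)=C1CO[Si](C)(C)C(C)(C)C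
F4 | step 16 | (5S)-4-({[tert-butyl(dimethyl)silyl]oxy}methyl)-5-{(2R,3R)-3-[(2Z)-4-(chloromethyl)penta-2,4-dien-1-yl]-3-methyloxiran-2-yl}-3-(hydroxymethyl)furan-2(5H)-one | ClCC(=C)/C=C\C[C@@]1(C)O[C@@H]1[C@H]1OC(=O)C(CO)=C1CO[Si](C)(C)C(C)(C)C
F5 | step 16 | [(5S)-4-({[tert-butyl(dimethyl)silyl]oxy}methyl)-5-{(2R,3R)-3-[(2Z)-4-(chloromethyl)penta-2,4-dien-1-yl]-3-methyloxiran-2-yl}-2-oxo-2,5-dihydrofuran-3-yl]methyl acetate | ClCC(=C)/C=C\C[C@@]1(C)O[C@@H]1[C@H]1OC(=O)C(COC(C)=O)=C1CO[Si](C)(C)C(C)(C)C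
F6 | step 16 | [(5S)-5-{(2R,3R)-3-[(2Z)-4-(chloromethyl)penta-2,4-dien-1-yl]-3-methyloxiran-2-yl}-4-(hydroxymethyl)-2-oxo-2,5-dihydrofuran-3-yl]methyl acetate | ClCC(=C)/C=C\C[C@@]1(C)O[C@@H]1[C@H]1OC(=O)C(COC(C)=O)=C1CO
F7 | step 16 | [(5S)-5-{(2R,3R)-3-[(2Z)-4-(chloromethyl)penta-2,4-dien-1-yl]-3-methyloxiran-2-yl}-4-formyl-2-oxo-2,5-dihydrofuran-3-yl]methyl acetate | ClCC(=C)/C=C\C[C@@]1(C)O[C@@H]1[C@H]1OC(=O)C(COC(C)=O)=C1C=O
F8 | step 16 | (1Z,4R,5R,6S,8S)-13-acetoxy-4,5-epoxy-8-hydroxygermacra-1,7(11),10(14)-trien-12,6-olide | O[C@H]1CC(=C)/C=C\C[C@@]2(C)O[C@@H]2[C@H]2OC(=O)C(COC(C)=O)=C12
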